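Atom labels: C1 lactone C=O, C2 the CH2 next to it, C3 ring-fusion CH, C4 ring-fusion C(CH3), C5 ether-ring CH2, C6 the carbon with CH3 and 10-phenyldecyl. The feature exploited lies in the lactone ring. C3 stands β to C1 and is bonded to C4, whose oxygen is acylated by C1. This is the retron of a homoenolate–ketone annulation, and the ether ring (O, C3, C4, C5, C6) provides the tether. Cutting C3–C4 and O–C1 leads to an acyclic keto enal, a tertiary-alkyl (E)-β-alkoxyacrolein carrying a methyl ketone. One chiral-carbene-catalysed isomerisation should close both rings and set C3 and C4; C6 comes from (R)-2-methylglycidol.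

Key step: step 8

Assumption: the face preference of the aminoindanol-derived triazolium on this untested donor cannot be derived safely from related annulations, so the (5aS,10bR) salt is written, and its equally accessible mirror image replaces it if the first run favours the (3S,4S) face.

Step 1
Reactants: 1 (9-bromononyl)benzene; 2 (R)-2-methylglycidol
Product: 5 (2S)-2-methyl-12-phenyldodecane-1,2-diol, via 9-phenylnonylmagnesium bromide 3 (not isolated), via chloromagnesium glycidolate 4 (not isolated)
Conditions: 1, Mg, THF, 45 °C (gives 3); 2, i-PrMgCl (1.0 equiv), THF, −40 °C (gives 4); 3 (1.3 equiv) added to 4, Li2CuCl4 (5 mol %), −40 → 0 °C; H2O quench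
Reagents that add atoms: none
Why: Copper-catalysed Grignard opening of an epoxide is an SN2 attack on the unsubstituted ring CH2, so no bond to the quaternary stereocentre (the future C6) is touched and its spatial arrangement passes unchanged into 5 (the descriptor turns S only through the changed priorities), while masking the hydroxyl as magnesium salt 4 spares a protecting-group pair and a Payne shift of 4 would be degenerate and thus harmless to the enantiomeric purity.

Step 2
Reactants: 5 (2S)-2-methyl-12-phenyldodecane-1,2-diol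
Product: 7 (2S)-2-methyl-2-(10-phenyldecyl)oxirane, via sodium alkoxide of the primary tosylate 6 (not isolated)
Conditions: NaH (2.5 equiv), 1-(p-toluenesulfonyl)imidazole (1.05 equiv), THF, 0 °C → rt; H2O quench
Reagents that add atoms: none
Why: One-pot diol-to-epoxide conversion: the primary alkoxide is sulfonylated far faster than the tertiary one, which then displaces the tosylate in a 3-exo-tet Williamson closure at the primary carbon, so the C–O bond of the stereocentre is retained.

Step 3
Reactants: 7 (2S)-2-methyl-2-(10-phenyldecyl)oxirane; 8 2-methyl-1,3-dithiane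
Product: 10 (2S)-2-methyl-1-(2-methyl-1,3-dithian-2-yl)-12-phenyldodecan-2-ol, via 2-lithio-2-methyl-1,3-dithiane 9 (not isolated)
Conditions: 8 (1.5 equiv), n-BuLi (1.45 equiv), THF, −30 → −10 °C; then 7, DMPU, −20 °C → rt; H2O quench
Reagents that add atoms: none
Why: Corey–Seebach umpolung, in which acetyl anion equivalent 9 opens the 2,2-disubstituted epoxide by SN2 attack at its CH2 (the future C5), DMPU raising the reactivity of the hindered carbanion and the stereocentre again staying untouched.

Step 4
Reactants: 10 (2S)-2-methyl-1-(2-methyl-1,3-dithian-2-yl)-12-phenyldodecan-2-ol; 11 ethyl propiolate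
Product: 12 ethyl (2E)-3-{[(2S)-2-methyl-1-(2-methyl-1,3-dithian-2-yl)-12-phenyldodecan-2-yl]oxy}prop-2-enoate
Conditions: 11 (3 equiv, in portions), PMe3 (0.5 equiv), CH2Cl2, 0 °C → rt
Reagents that add atoms: none
Why: Phosphine-catalysed oxa-Michael addition to an alkynoate, in which the PMe3–propiolate zwitterion deprotonates the alcohol and the alkoxide adds to 11 to give the (E)-β-alkoxyacrylate, the small and strongly nucleophilic PMe3 being the catalyst known to carry tertiary alcohols through this reaction.

Step 5
Reactants: 12 ethyl (2E)-3-{[(2S)-2-methyl-1-(2-methyl-1,3-dithian-2-yl)-12-phenyldodecan-2-yl]oxy}prop-2-enoate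
Product: 13 (2E)-3-{[(2S)-2-methyl-1-(2-methyl-1,3-dithian-2-yl)-12-phenyldodecan-2-yl]oxy}prop-2-en-1-ol
Conditions: i-Bu2AlH (2.3 equiv), CH2Cl2, −78 °C; Na2SO4·10H2O, → rt, filtration
Reagents that add atoms: none
Why: 1,2-Reduction of the vinylogous carbonate by i-Bu2AlH delivers two hydrides to the ester carbon without touching thioacetal or enol ether, and the neutral hydrated-salt quench avoids ionisation of the acid-labile 3-alkoxyallyl alcohol.

Step 6
Reactants: 13 (2E)-3-{[(2S)-2-methyl-1-(2-methyl-1,3-dithian-2-yl)-12-phenyldodecan-2-yl]oxy}prop-2-en-1-ol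
Product: 14 (2E)-3-{[(2S)-2-methyl-1-(2-methyl-1,3-dithian-2-yl)-12-phenyldodecan-2-yl]oxy}prop-2-enal
Conditions: activated MnO2 (15 equiv), CH2Cl2, rt; filtration through Celite
Reagents that add atoms: none
Why: MnO2 oxidation of an allylic alcohol is heterogeneous and neutral, stops at the aldehyde, keeps the E geometry and leaves thioacetals alone.

Step 7
Reactants: 14 (2E)-3-{[(2S)-2-methyl-1-(2-methyl-1,3-dithian-2-yl)-12-phenyldodecan-2-yl]oxy}prop-2-enal
Product: 15 (2E)-3-{[(4S)-4-methyl-2-oxo-14-phenyltetradecan-4-yl]oxy}prop-2-enal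
Conditions: MeI (15 equiv), CaCO3 (5 equiv), MeCN–H2O 9:1, 35 °C, dark
Reagents that add atoms: water, O
Why: Alkylative thioacetal hydrolysis, in which S-methylation makes sulfur a leaving group and water captures the thionium ion, runs near neutrality under CaCO3 buffering, conditions under which β-alkoxyacrylates are known to survive and which should also spare the vinylogous formate and the base-sensitive β-oxy ketone, so that 15 is unmasked last and used at once.

Step 8
Reactants: 15 (2E)-3-{[(4S)-4-methyl-2-oxo-14-phenyltetradecan-4-yl]oxy}prop-2-enal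
Product: 18 plakortolide ether (3aR,5S,6aR)-5,6a-dimethyl-5-(10-phenyldecyl)tetrahydrofuro[3,2-b]furan-2(3H)-one, via extended Breslow dienaminol 16 (not isolated), via acyl azolium alkoxide 17 (not isolated)
Conditions: (5aS,10bR)-2-mesityl-5a,10b-dihydro-4H,6H-indeno[2,1-b][1,2,4]triazolo[4,3-d][1,4]oxazin-2-ium tetrafluoroborate (20 mol %), KN(SiMe3)2 (18 mol %), toluene, rt, 15 min; then 15 by syringe pump (final 0.01 M), 4 Å MS, rt → 40 °C
Reagents that add atoms: none
Why: Proposed new method: the free carbene adds to the aldehyde carbon C1 of 15 and a proton shift gives the conjugated dienaminol 16, whose electron density emerges at C3; C3 attacks the ketone carbon C4, the azolium enol tautomerises to acyl azolium alkoxide 17, and the C4 alkoxide is acylated at C1, which expels the carbene and gives 18. The closest known reaction type is the carbene-catalysed intramolecular homoenolate addition of carbon-substituted enals to tethered ketones giving cis-fused bicyclic γ-butyrolactones; an oxygen substituent on the donor carbon is untried, but it should not switch off the vinylogous push of the enaminol toward C3 and it stabilises developing charge there inductively. The ether ring (O, C3, C4, C5, C6) closes 5-exo-trig on the ketone and the lactone ring (O, C1, C2, C3, C4) closes 5-exo-trig on the acyl azolium. C3 is fixed by the face of 16 left open by the indane wall of the catalyst, C4 by the fact that only an alkoxide cis to the C2 arm can reach C1 in a bicyclo[3.3.0] frame, so that a trans adduct can only revert, and C6 is a spectator whose CH3 and chain differ too little to oppose the catalyst. The step needs attack through C3 and not through C1 or C2: the three-atom tether O–C6–C5 makes attack by C3 a five-ring closure, helped by the gem-disubstituted C6, whereas C1 would need a seven-membered and a protonation-derived C2 enolate a six-membered transition state. Carbene made beforehand with slightly less KN(SiMe3)2 than azolium leaves neither free base nor an acidic ammonium ion, which limits protonation at C3, the ensuing loss of the tertiary alkoxide and E1cB across C5–C6, while slow addition at high dilution suppresses enal self-annulation.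

Compound list
1 | (9-bromononyl)benzene | BrCCCCCCCCCc1ccccc1 | starting material
2 | (R)-2-methylglycidol, [(2R)-2-methyloxiran-2-yl]methanol | C[C@@]1(CO)CO1 | starting material
3 | (9-phenylnonyl)magnesium bromide | Br[Mg]CCCCCCCCCc1ccccc1 | intermediate
4 | chloromagnesium alkoxide of 2 | C[C@@]1(CO[Mg]Cl)CO1 | intermediate
5 | (2S)-2-methyl-12-phenyldodecane-1,2-diol | C[C@@](O)(CO)CCCCCCCCCCc1ccccc1 | intermediate
6 | sodium (2S)-2-methyl-12-phenyl-1-(tosyloxy)dodecan-2-olate | C[C@@]([O-])(COS(=O)(=O)c1ccc(C)cc1)CCCCCCCCCCc1ccccc1.[Na+] | intermediate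
7 | (2S)-2-methyl-2-(10-phenyldecyl)oxirane | C[C@]1(CCCCCCCCCCc2ccccc2)CO1 | intermediate
8 | 2-methyl-1,3-dithiane | CC1SCCCS1 | starting material
9 | 2-lithio-2-methyl-1,3-dithiane | [Li]C1(C)SCCCS1 | intermediate
10 | (2S)-2-methyl-1-(2-methyl-1,3-dithian-2-yl)-12-phenyldodecan-2-ol | CC1(SCCCS1)C[C@](C)(CCCCCCCCCCc1ccccc1)O | intermediate
11 | ethyl propiolate | C#CC(=O)OCC | starting material
12 | ethyl (2E)-3-{[(2S)-2-methyl-1-(2-methyl-1,3-dithian-2-yl)-12-phenyldodecan-2-yl]oxy}prop-2-enoate | CC1(SCCCS1)C[C@](C)(CCCCCCCCCCc1ccccc1)O/C=C/C(=O)OCC | intermediate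
13 | (2E)-3-{[(2S)-2-methyl-1-(2-methyl-1,3-dithian-2-yl)-12-phenyldodecan-2-yl]oxy}prop-2-en-1-ol | CC1(SCCCS1)C[C@](C)(CCCCCCCCCCc1ccccc1)O/C=C/CO | intermediate
14 | (2E)-3-{[(2S)-2-methyl-1-(2-methyl-1,3-dithian-2-yl)-12-phenyldodecan-2-yl]oxy}prop-2-enal | CC1(SCCCS1)C[C@](C)(CCCCCCCCCCc1ccccc1)O/C=C/C=O | intermediate
15 | (2E)-3-{[(4S)-4-methyl-2-oxo-14-phenyltetradecan-4-yl]oxy}prop-2-enal | CC(=O)C[C@](C)(CCCCCCCCCCc1ccccc1)O/C=C/C=O | intermediate
16 | extended Breslow dienaminol from 15 and the (5aS,10bR) carbene (homoenolate equivalent, enaminol geometry open) | CC(=O)C[C@](C)(CCCCCCCCCCc1ccccc1)O/C=C/C(O)=C1N(c2c(C)cc(C)cc2C)N=C2CO[C@H]3Cc4ccccc4[C@H]3N12 | intermediate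
17 | acyl azolium alkoxide: ether ring closed, C3–C4 formed, C4 alkoxide cis to the C2–C1 acyl azolium arm | C[C@]1(CCCCCCCCCCc2ccccc2)C[C@@](C)([O-])[C@@H](CC(=O)c2[n+](-c3c(C)cc(C)cc3C)nc3CO[C@H]4Cc5ccccc5[C@H]4n23)O1 | intermediate
18 | plakortolide ether, (3aR,5S,6aR)-5,6a-dimethyl-5-(10-phenyldecyl)tetrahydrofuro[3,2-b]furan-2(3H)-one (C3 R, C4 R, C6 S) | C[C@]1(CCCCCCCCCCc2ccccc2)C[C@@]2(C)OC(=O)C[C@H]2O1 | target

Total step count: 8. Longest linear sequence: 8 steps (from 1 or 2 to 18).

Steps most likely to fail

Step 8. The homoenolate may be protonated at C3 faster than it attacks the unactivated ketone, after which the tertiary alkoxide is expelled from the azolium enolate. The ketone may lose its β-oxy substituent by base-induced elimination, which would also quench the carbene. Facial discrimination by the catalyst may be poor.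
- The fallback uses known chemistry only. It sets out from 10 and comes back at 18.
- Alkylative hydrolysis of 10 (MeI, CaCO3, aq MeCN) should give (4S)-4-hydroxy-4-methyl-14-phenyltetradecan-2-one F1.
- Compound 11 is deprotonated (LiN(i-Pr)2, THF, −78 °C) to ethyl 3-lithiopropiolate F2.
- 2.5 equiv of F2 add to F1 and give ethyl (6S)-4,6-dihydroxy-4,6-dimethyl-16-phenylhexadec-2-ynoate F3 as both C4 epimers.
- Semihydrogenation (H2, Pd/CaCO3 poisoned with Pb(OAc)2, quinoline, EtOAc) gives ethyl (2Z,6S)-4,6-dihydroxy-4,6-dimethyl-16-phenylhexadec-2-enoate F4.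
- F4 lactonises on standing to 5-[(2S)-2-hydroxy-2-methyl-12-phenyldodecyl]-5-methylfuran-2(5H)-one F5.
- Catalytic DBU (CH2Cl2, rt) then triggers the 5-exo-trig oxa-Michael addition of the C6 hydroxyl to C3. For reasons of strain this can only give cis-fused bicycles.
- The products are 18 and (3aS,5S,6aS)-5,6a-dimethyl-5-(10-phenyldecyl)tetrahydrofuro[3,2-b]furan-2(3H)-one F6, to be parted by chromatography. The price is the absence of control at C4.

Step 7. During the long exposure to aqueous acetonitrile, the alkoxyacrolein unit may be cleaved hydrolytically, or elimination may occur across C5–C6.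
- The fallback sets out from 12 and comes back at 15. The enal is created last, under anhydrous buffered conditions.
- The thioacetal of 12 is hydrolysed first (MeI, CaCO3, aq MeCN), an operation known in the presence of β-alkoxyacrylates. It gives ethyl (2E)-3-{[(4S)-4-methyl-2-oxo-14-phenyltetradecan-4-yl]oxy}prop-2-enoate F7.
- i-Bu2AlH (3.5 equiv, CH2Cl2, −78 °C) reduces ester and ketone to (4S)-4-{[(1E)-3-hydroxyprop-1-en-1-yl]oxy}-4-methyl-14-phenyltetradecan-2-ol F8. Both C2 epimers form, which is of no consequence.
- Dess–Martin periodinane buffered with NaHCO3 (CH2Cl2, 0 °C) oxidises both carbinols to 15.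

Step 4. Conjugate addition of the crowded tertiary hydroxyl, which is flanked by the neopentyl-type dithiane carbon, may be slower than phosphine-induced oligomerisation of the alkynoate.
- The fallback sets out from 7 and comes back at 15. It replaces the bulky ketone mask by a small, flat one.
- Isopropenylmagnesium bromide with Li2CuCl4 (5 mol %, THF, −30 → 0 °C) opens 7 to (4S)-2,4-dimethyl-14-phenyltetradec-1-en-4-ol F9.
- 11 and PMe3 give ethyl (2E)-3-{[(4S)-2,4-dimethyl-14-phenyltetradec-1-en-4-yl]oxy}prop-2-enoate F10.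
- OsO4 (2 mol %) and NMO (acetone–H2O) dihydroxylate the isolated 1,1-disubstituted alkene in preference to the acceptor-substituted one. This gives ethyl (2E)-3-{[(4S)-1,2-dihydroxy-2,4-dimethyl-14-phenyltetradecan-4-yl]oxy}prop-2-enoate F11.
- NaIO4 cleaves F11 to the keto acrylate F7. The reduction and double oxidation described for step 7 then lead through the diol F8 to 15.

Further compounds
F1 | step 8 | (4S)-4-hydroxy-4-methyl-14-phenyltetradecan-2-one | CC(=O)C[C@](C)(CCCCCCCCCCc1ccccc1)O
F2 | step 8 | ethyl 3-lithiopropiolate | [Li]C#CC(=O)OCC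
F3 | step 8 | ethyl (6S)-4,6-dihydroxy-4,6-dimethyl-16-phenylhexadec-2-ynoate (both C4 epimers) | CCOC(=O)C#CC(C)(O)C[C@](C)(CCCCCCCCCCc1ccccc1)O
F4 | step 8 | ethyl (2Z,6S)-4,6-dihydroxy-4,6-dimethyl-16-phenylhexadec-2-enoate (both C4 epimers) | CCOC(=O)/C=C\C(C)(O)C[C@](C)(CCCCCCCCCCc1ccccc1)O
F5 | step 8 | 5-[(2S)-2-hydroxy-2-methyl-12-phenyldodecyl]-5-methylfuran-2(5H)-one (both C5 epimers) | CC1(C[C@](C)(CCCCCCCCCCc2ccccc2)O)OC(=O)C=C1
F6 | step 8 | (3aS,5S,6aS)-5,6a-dimethyl-5-(10-phenyldecyl)tetrahydrofuro[3,2-b]furan-2(3H)-one | C[C@]1(CCCCCCCCCCc2ccccc2)C[C@]2(C)OC(=O)C[C@@H]2O1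
F7 | step 7 | ethyl (2E)-3-{[(4S)-4-methyl-2-oxo-14-phenyltetradecan-4-yl]oxy}prop-2-enoate | CC(=O)C[C@](C)(CCCCCCCCCCc1ccccc1)O/C=C/C(=O)OCC
F8 | step 7 | (4S)-4-{[(1E)-3-hydroxyprop-1-en-1-yl]oxy}-4-methyl-14-phenyltetradecan-2-ol (both C2 epimers) | CC(O)C[C@](C)(CCCCCCCCCCc1ccccc1)O/C=C/CO
F9 | step 4 | (4S)-2,4-dimethyl-14-phenyltetradec-1-en-4-ol | CC(=C)C[C@](C)(CCCCCCCCCCc1ccccc1)O
F10 | step 4 | ethyl (2E)-3-{[(4S)-2,4-dimethyl-14-phenyltetradec-1-en-4-yl]oxy}prop-2-enoate | CC(=C)C[C@](C)(CCCCCCCCCCc1ccccc1)O/C=C/C(=O)OCC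
F11 | step 4 | ethyl (2E)-3-{[(4S)-1,2-dihydroxy-2,4-dimethyl-14-phenyltetradecan-4-yl]oxy}prop-2-enoate (both C2 epimers) | CC(O)(CO)C[C@](C)(CCCCCCCCCCc1ccccc1)O/C=C/C(=O)OCC
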